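I count amounts: each product costs the flask two protons' worth of free base, one to free a nucleophile and one for the acid set free.

    nucleophile + acid set free ⇌ protonated nucleophile, settled at all times (K1 = 36000 L mol⁻¹)
    electrophile + nucleophile → acid set free + product (k2 = 49 L mol⁻¹ h⁻¹)
    electrophile + protic impurity → quenched substrate (k3 = 48 L mol⁻¹ h⁻¹)
    acid set free + free base ⇌ salt of the base, settled at all times (K4 = 38000 L mol⁻¹)
    free base + product ⇌ idle adduct, settled at all times (K5 = 470 L mol⁻¹)

electrophile 20 mM; protonated nucleophile 18.0 mM; protic impurity 2.00 mM; time 30 h

- the concentration of free base at which the part of the electrophile that has reacted at 30 h is just 50%, in mM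

I let the protic impurity take its whole 2.00 mM of electrophile, so the target means 8.00 mM of product. I also let the free base take protons first and ignore the idle adduct. Once I count the base as bound, acid stands at concentration a and free nucleophile falls to c/(K1·a), where c is the electrophile remaining, equal here to the nucleophile remaining in all forms. Product then forms at c²/(τ·a), with the creep time τ = K1/k2, 735 h. Each product adds two to a, so a = 2c·√(t/τ), counting the whole run as creep and holding c fixed. The two times are therefore 30 h and τ: their ratio is 0.0408, or ten to the power −1.39, and its root is 0.202. With c at 10.0 mM:

| Step | Amount |
|---|---|
| Base at two per product | 16.0 mM |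
| Acid standing at the end | 4.04 mM |
| Base asked | 12.0 mM |

The forecast, for which the impurity “is fully consumed”, gives 13 mM.

The flask needs 13.0 mM, and 0.726% of that charge is still free at 30.0 h. Solving the same balance with τ for that charge at 90.0 h puts the electrophile remaining at 8.52 mM, and so 57.4% of the electrophile used; the flask shows 57.1% at that time.

Its constants were set for the occasion; the flask was simulated.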